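**Strategy.** Everything rests on making the cyclopentane (C1–C5, guaiane numbering) last among the carbocycles by a santonin-type dienone photorearrangement. The precursor is a decalin: a cross-conjugated cyclohexadienone (C1–C5 plus C10) fused to a cyclohexane through a C5–C10 bond that the target lacks. On irradiation in aqueous acetic acid C1 bonds to C5, closing the five-membered ring; the temporary C5–C10 bond then fragments, enlarging the cyclohexane to the cycloheptane, and water enters at C10. The step exploits the fact that the five- and seven-membered rings share C1–C5 with the C10 methyl carbinol next to C1, and sets H-1 and C10 together. The oxirane is added afterwards.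

Key step: step 5

Remark on the chemistry: atoms carry guaiane numbers throughout (the decalins 10 and 11 are numbered as eudesmanes, so each atom keeps its number through step 5), α is the face of H-1, TBS is tert-butyldimethylsilyl, and enone 1 is assumed to be a catalogue building block in its (R) form.

Step 1
Reactants: 1 (R)-4-(tert-butyldimethylsilyloxy)cyclohex-2-en-1-one; 2 iodomethane
Product: 4 (4R)-4-(tert-butyldimethylsilyloxy)-6-methylcyclohex-2-en-1-one (C6 epimers), via lithium dienolate 3 (not isolated)
Conditions: LiN(iPr)2, THF, −78 °C; MeI, −78 → −30 °C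
Reagents that add atoms: iodomethane, CI
Why: Kinetic α′-deprotonation gives the cross-conjugated lithium dienolate 3, whose C-methylation (enolate alkylation) installs the future C10 methyl; the new centre forms as an epimer mixture, which is irrelevant because it is re-enolised in step 3.

Step 2
Reactants: 4 (4R)-4-(tert-butyldimethylsilyloxy)-6-methylcyclohex-2-en-1-one; 5 isopropylmagnesium chloride
Product: 7 (4R,5S)-4-(tert-butyldimethylsilyloxy)-5-isopropyl-2-methylcyclohexan-1-one (C2 epimers), via magnesium enolate 6 (not isolated)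
Conditions: iPrMgCl, CuBr·SMe2 (10 mol %), THF, −40 °C; aq NH4Cl
Reagents that add atoms: isopropylmagnesium chloride, CC(C)[Mg]Cl
Why: Copper-catalysed conjugate addition of the Grignard reagent, in which the isopropyl group enters the β-carbon anti to the neighbouring silyloxy group and so sets the trans C7/C8 relationship of the target.

Step 3
Reactants: 7 (4R,5S)-4-(tert-butyldimethylsilyloxy)-5-isopropyl-2-methylcyclohexan-1-one; 8 ethyl vinyl ketone
Product: 10 8β-(tert-butyldimethylsilyloxy)-7βH-eudesm-4-en-3-one, via Michael adduct 9 (not isolated)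
Conditions: ethyl vinyl ketone, KOH, EtOH, −10 °C → rt, then reflux
Reagents that add atoms: ethyl vinyl ketone (pent-1-en-3-one), CCC(=O)C=C
Why: Robinson annulation, in which the more substituted enolate adds to the enone by axial attack on the half-chair that keeps isopropyl and silyloxy equatorial (the face trans to the silyloxy group, the sense known for dihydrocarvone giving 10-epi-α-cyperone), fixing the C10 quaternary centre with its methyl cis to OTBS and trans to isopropyl before aldol condensation closes ring A.

Step 4
Reactants: 10 8β-(tert-butyldimethylsilyloxy)-7βH-eudesm-4-en-3-one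
Product: 11 8β-(tert-butyldimethylsilyloxy)-7βH-eudesma-1,4-dien-3-one
Conditions: DDQ (2,3-dichloro-5,6-dicyano-1,4-benzoquinone), dioxane, reflux
Reagents that add atoms: none
Why: DDQ dehydrogenation of the 4-en-3-one under neutral conditions introduces the C1=C2 double bond and gives the cross-conjugated dienone without touching a stereocentre.

Step 5
Reactants: 11 8β-(tert-butyldimethylsilyloxy)-7βH-eudesma-1,4-dien-3-one
Product: 13 8β-(tert-butyldimethylsilyloxy)-10α-hydroxy-1αH,7βH-guai-4-en-3-one, via cyclopropane-fused oxyallyl zwitterion 12 (not isolated)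
Conditions: hν (medium-pressure Hg lamp, Pyrex), AcOH–H2O (1:1), N2, 15 °C
Reagents that add atoms: water, O
Why: n→π* excitation of the cross-conjugated dienone leads to bonding between C1 and C5 (the termini of the C1–C5 pentadienone unit of ring A), giving the cyclopropane-fused oxyallyl zwitterion 12, which is protonated on oxygen; the resulting cyclopropylcarbinyl cation, centred on C4, breaks the temporary C5–C10 bond as water attacks C10. The closest known reaction type is the photorearrangement of santonin-type 4-methyl-1,4-dien-3-ones in aqueous acetic acid to 10-hydroxy hydroazulenones (santonin to isophotosantonic lactone). The five-membered ring closes by a photochemical disrotatory 4π electrocyclic closure of the pentadienone (Nazarov-like, C1–C5 bond), whereas the seven-membered ring is not closed at all but results from fragmentation of the C5–C10 bond shared by the cyclopropane and the six-membered ring. H-1 is fixed by the cis fusion that ring B must keep on the transient cyclopropane (C6 and C9 on one side, so H-1 ends cis to C9 and the C10 methyl lies over the five-membered ring), and C10 is set by backside entry of water with inversion, which places the hydroxyl cis to H-1 (10α-OH, 1α-H); C7 and C8 are not touched. The step needs fragmentation of C5–C10 and not of C1–C10 (spiro[4.5] ketone) or a 1,4-shift to the lumiketone: the C4 methyl, which stabilises positive charge next to C5, and the protic acidic medium, which traps the zwitterion, secure this. The product enone absorbs too, so irradiation through Pyrex is stopped when 11 is consumed.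

Step 6
Reactants: 13 8β-(tert-butyldimethylsilyloxy)-10α-hydroxy-1αH,7βH-guai-4-en-3-one; 14 p-toluenesulfonyl hydrazide
Product: 15 C3 tosylhydrazone of 13
Conditions: TsNHNH2, EtOH, AcOH (cat.), 50 °C
Reagents that add atoms: p-toluenesulfonyl hydrazide, Cc1ccc(cc1)S(=O)(=O)NN
Why: Condensation of the cyclopentenone carbonyl with the hydrazide (hydrazone formation) gives the α,β-unsaturated tosylhydrazone under conditions too mild to dehydrate the C10 carbinol, and no stereocentre is affected.

Step 7
Reactants: 15 C3 tosylhydrazone of 13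
Product: 17 8β-(tert-butyldimethylsilyloxy)-1αH,5βH,7βH-guai-3-en-10α-ol, via allylic diazene 16 (not isolated)
Conditions: catecholborane (3 equiv), CHCl3, 0 °C → rt; NaOAc·3H2O, reflux
Reagents that add atoms: none
Why: Kabalka reduction of the unsaturated tosylhydrazone with alkene transposition, in which hydride adds to C3 from the open α face (the β face is screened by C10 and its methyl), sulfinate loss gives the 3β-diazene 16, and its suprafacial retro-ene loss of N2 delivers hydrogen to C5 on the β face while the double bond moves to C3=C4, setting the trans ring fusion (the sense by which cholest-4-en-3-one gives 5β-cholest-3-ene).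

Step 8
Reactants: 17 8β-(tert-butyldimethylsilyloxy)-1αH,5βH,7βH-guai-3-en-10α-ol
Product: 18 1αH,5βH,7βH-guai-3-ene-8β,10α-diol
Conditions: HF·pyridine, pyridine, THF, 0 °C → rt
Reagents that add atoms: none
Why: Fluoride-induced desilylation under buffered conditions frees the C8 hydroxyl without ionising the tertiary alcohol or isomerising the trisubstituted alkene.

Step 9
Reactants: 18 1αH,5βH,7βH-guai-3-ene-8β,10α-diol; 19 4-acetoxybenzoyl chloride
Product: 20 10α-hydroxy-1αH,5βH,7βH-guai-3-en-8β-yl 4-acetoxybenzoate
Conditions: 4-acetoxybenzoyl chloride, pyridine, DMAP (cat.), CH2Cl2, 0 °C → rt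
Reagents that add atoms: 4-acetoxybenzoyl chloride, CC(=O)Oc1ccc(cc1)C(Cl)=O
Why: DMAP-catalysed acylation (nucleophilic catalysis) esterifies the secondary C8 hydroxyl with retention and leaves the tertiary C10 hydroxyl free.

Step 10
Reactants: 20 10α-hydroxy-1αH,5βH,7βH-guai-3-en-8β-yl 4-acetoxybenzoate
Product: 21 3α,4α-epoxy-10α-hydroxy-1αH,5βH,7βH-guaian-8β-yl 4-acetoxybenzoate
Conditions: mCPBA, NaHCO3, CH2Cl2, 0 °C
Reagents that add atoms: meta-chloroperoxybenzoic acid, OOC(=O)c1cccc(Cl)c1
Why: Prilezhaev epoxidation of the only alkene, in which hydrogen bonding of the peracid to the 10α-hydroxyl (Henbest direction) and screening of the β face near C2/C3 by the C10 methyl should deliver oxygen to the α face and give the 3α,4α-oxirane.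

Step 11
Reactants: 21 3α,4α-epoxy-10α-hydroxy-1αH,5βH,7βH-guaian-8β-yl 4-acetoxybenzoate
Product: 22 3α,4α-epoxy-10α-hydroxy-1αH,5βH,7βH-guaian-8β-yl 4-hydroxybenzoate (target)
Conditions: pyrrolidine (3 equiv), CH2Cl2, 0 °C → rt
Reagents that add atoms: none
Why: Aminolysis of the activated aryl acetate is far faster than attack on the hindered secondary benzoate or on the trisubstituted oxirane, so the phenol is released chemoselectively.

**Compound list**

1 | (R)-4-(tert-butyldimethylsilyloxy)cyclohex-2-en-1-one | O=C1C=C[C@H](O[Si](C)(C)C(C)(C)C)CC1 | starting material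
2 | iodomethane | CI | starting material
3 | lithium cross-conjugated dienolate of 1 (deprotonated at C6) | C1=CC(O[Li])=CC[C@H]1O[Si](C)(C)C(C)(C)C | intermediate
4 | (4R)-4-(tert-butyldimethylsilyloxy)-6-methylcyclohex-2-en-1-one (C6 epimers) | C1=CC(=O)C(C)C[C@H]1O[Si](C)(C)C(C)(C)C | intermediate
5 | isopropylmagnesium chloride | CC(C)[Mg]Cl | starting material
6 | chloromagnesium enolate from conjugate addition (enolate towards the isopropyl-bearing carbon) | CC(C)[C@@H]1C=C(O[Mg]Cl)C(C)C[C@H]1O[Si](C)(C)C(C)(C)C | intermediate
7 | (4R,5S)-4-(tert-butyldimethylsilyloxy)-5-isopropyl-2-methylcyclohexan-1-one (OTBS and isopropyl trans, C2 epimers) | CC(C)[C@@H]1CC(=O)C(C)C[C@H]1O[Si](C)(C)C(C)(C)C | intermediate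
8 | ethyl vinyl ketone (pent-1-en-3-one) | CCC(=O)C=C | starting material
9 | (2R,4R,5S)-4-(tert-butyldimethylsilyloxy)-5-isopropyl-2-methyl-2-(3-oxopentyl)cyclohexan-1-one (methyl cis to OTBS, trans to isopropyl) | CC(C)[C@@H]1CC(=O)[C@](C)(CCC(=O)CC)C[C@H]1O[Si](C)(C)C(C)(C)C | intermediate
10 | 8β-(tert-butyldimethylsilyloxy)-7βH-eudesm-4-en-3-one (10β-methyl cis to 8β-OTBS, trans to 7α-isopropyl) | CC(C)[C@@H]1CC2=C(C)C(=O)CC[C@]2(C)C[C@H]1O[Si](C)(C)C(C)(C)C | intermediate
11 | 8β-(tert-butyldimethylsilyloxy)-7βH-eudesma-1,4-dien-3-one | CC(C)[C@@H]1CC2=C(C)C(=O)C=C[C@]2(C)C[C@H]1O[Si](C)(C)C(C)(C)C | intermediate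
12 | cyclopropane-fused oxyallyl zwitterion (C1–C5–C10 cyclopropane, H-1 cis to C9) | CC(C)[C@@H]1C[C@]23[C+](C)C([O-])=C[C@H]2[C@]3(C)C[C@H]1O[Si](C)(C)C(C)(C)C | intermediate
13 | 8β-(tert-butyldimethylsilyloxy)-10α-hydroxy-1αH,7βH-guai-4-en-3-one | CC(C)[C@@H]1CC2=C(C)C(=O)C[C@H]2[C@](C)(O)C[C@H]1O[Si](C)(C)C(C)(C)C | intermediate
14 | p-toluenesulfonyl hydrazide | Cc1ccc(cc1)S(=O)(=O)NN | starting material
15 | C3 tosylhydrazone of 13 | CC(C)[C@@H]1CC2=C(C)C(=NNS(=O)(=O)c3ccc(C)cc3)C[C@H]2[C@](C)(O)C[C@H]1O[Si](C)(C)C(C)(C)C | intermediate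
16 | 3β-diazenyl-8β-(tert-butyldimethylsilyloxy)-1αH,7βH-guai-4-en-10α-ol (allylic diazene) | CC(C)[C@@H]1CC2=C(C)[C@@H](N=N)C[C@H]2[C@](C)(O)C[C@H]1O[Si](C)(C)C(C)(C)C | intermediate
17 | 8β-(tert-butyldimethylsilyloxy)-1αH,5βH,7βH-guai-3-en-10α-ol | CC(C)[C@@H]1C[C@H]2[C@@H](CC=C2C)[C@](C)(O)C[C@H]1O[Si](C)(C)C(C)(C)C | intermediate
18 | 1αH,5βH,7βH-guai-3-ene-8β,10α-diol | CC(C)[C@@H]1C[C@H]2[C@@H](CC=C2C)[C@](C)(O)C[C@H]1O | intermediate
19 | 4-acetoxybenzoyl chloride | CC(=O)Oc1ccc(cc1)C(Cl)=O | starting material
20 | 10α-hydroxy-1αH,5βH,7βH-guai-3-en-8β-yl 4-acetoxybenzoate | CC(C)[C@@H]1C[C@H]2[C@@H](CC=C2C)[C@](C)(O)C[C@H]1OC(=O)c1ccc(OC(C)=O)cc1 | intermediate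
21 | 3α,4α-epoxy-10α-hydroxy-1αH,5βH,7βH-guaian-8β-yl 4-acetoxybenzoate | CC(C)[C@@H]1C[C@H]2[C@@H](C[C@H]3O[C@]32C)[C@](C)(O)C[C@H]1OC(=O)c1ccc(OC(C)=O)cc1 | intermediate
22 | 3α,4α-epoxy-10α-hydroxy-1αH,5βH,7βH-guaian-8β-yl 4-hydroxybenzoate (CNP0225095.2) | CC(C)[C@@H]1C[C@H]2[C@@H](C[C@H]3O[C@]32C)[C@](C)(O)C[C@H]1OC(=O)c1ccc(O)cc1 | target

**Totals.** Total step count: 11. Longest linear sequence: 11 steps (from 1).

**Steps most likely to fail**

Step 10: the peracid may attack the β face of the cyclopentene, because the directing 10α-hydroxyl is two carbons away from the alkene and the steric bias of the trans-fused ring is small. The fallback sets out from 20 and inverts the sense of oxygen delivery by a halohydrin sequence. NBS in THF–H2O at 0 °C should form the bromonium ion on the face the peracid prefers, and water should open it at the tertiary C4 from the other face, giving the 3β-bromo-4α-hydroxy bromohydrin F4. K2CO3 in MeOH then closes the oxirane by displacement of bromide with inversion at C3 (3α,4α) and removes the aryl acetate in the same flask, so the route is rejoined at 22.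

Step 7: hydroboration of the hindered C=N bond may be slow or may take place from the β face, which would end in the cis-fused alkene, and simple reduction without transposition can compete. The fallback sets out from 13 and sets C5 by protonation instead of by the retro-ene transfer. Li in NH3/THF with t-BuOH (1 equiv) at −78 °C should protonate the β-carbanion at C5 to the trans-fused enolate, which is trapped regiospecifically with PhNTf2 as the C3 enol triflate F3. Pd(OAc)2, PPh3, Bu3N and HCO2H in DMF at 60 °C should then reduce the triflate to the C3=C4 alkene, returning to the route at 17.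

Step 3: attack of the enolate on the face cis to the silyloxy group (erosion of facial selectivity) and base-induced polymerisation of the vinyl ketone would give a C10 epimer mixture and low conversion. The fallback sets out from 7 and puts the quaternary centre under auxiliary control. Condensation with (R)-1-phenylethylamine (toluene, TsOH cat., water separator) gives the N-(1-phenylethyl)imine F1. Its secondary enamine tautomer should add to ethyl vinyl ketone (THF, rt) at the more substituted carbon on the face away from the phenyl group, with auxiliary and substrate bias matched, giving the adduct imine F2. Aqueous AcOH liberates diketone 9, here isolated, which NaOMe in MeOH cyclises, rejoining the route at 10.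

**Further compounds**

F1 | step 3 | N-[(1R)-1-phenylethyl]imine of 7 | CC(C)[C@@H]1CC(=N[C@H](C)c2ccccc2)C(C)C[C@H]1O[Si](C)(C)C(C)(C)C
F2 | step 3 | N-[(1R)-1-phenylethyl]imine of Michael adduct 9 | CC(C)[C@@H]1CC(=N[C@H](C)c2ccccc2)[C@](C)(CCC(=O)CC)C[C@H]1O[Si](C)(C)C(C)(C)C
F3 | step 7 | 8β-(tert-butyldimethylsilyloxy)-10α-hydroxy-1αH,5βH,7βH-guai-3-en-3-yl trifluoromethanesulfonate | CC(C)[C@@H]1C[C@H]2[C@@H](CC(OS(=O)(=O)C(F)(F)F)=C2C)[C@](C)(O)C[C@H]1O[Si](C)(C)C(C)(C)C
F4 | step 10 | 3β-bromo-4α,10α-dihydroxy-1αH,5βH,7βH-guaian-8β-yl 4-acetoxybenzoate | CC(C)[C@@H]1C[C@H]2[C@@H](C[C@H](Br)[C@@]2(C)O)[C@](C)(O)C[C@H]1OC(=O)c1ccc(OC(C)=O)cc1
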